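At 6.0 d the over-reaction product shows how long the target has stood beside free reagent, so we watch free reagent over time.

| flask | substrate | reagent | remark | time |
|---|---|---|---|---|
| Tuesday's | 0.050 M | 0.20 M | run made earlier |  |
| Thursday's | 0.034 M | 0.20 M | run made earlier |  |
| Wednesday's | 0.075 M | 0.20 M | run made earlier |  |
| Saturday's | 0.050 M | 0.10 M | run made earlier |  |
| elm | 0.050 M | 0.200 M (fed, over 30 h) | all else is in the flask from the start; the feed brings no volume worth counting | 6.0 d |
| maple | 0.050 M | 0.200 M (fed, over 5.0 d) | all else is in the flask from the start; the feed brings no volume worth counting | 6.0 d |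
| birch | 0.050 M (fed, over 5.0 d) | 0.200 M | all else is in the flask from the start; the feed brings no volume worth counting | 6.0 d |
| ash | 0.050 M | 0.200 M | everything together at the start | 6.0 d |

- Tuesday's (time / d: over-reaction product / %, target / %): 0.250: 0.9, 12.1; 0.500: 4.7, 14.7; 0.833: 8.4, 15.8; 1.25: 13.5, 16.2; 2.00: 22.5, 15.4; 4.00: 42.0, 11.2
- Thursday's (time / d: over-reaction product / %, target / %): 0.250: 1.5, 12.4; 0.500: 4.9, 14.4; 0.833: 9.3, 15.2; 1.25: 15.1, 15.3; 2.00: 25.5, 13.8; 4.00: 45.5, 10.6
- Wednesday's (time / d: over-reaction product / %, target / %): 0.250: 1.7, 12.5; 0.500: 2.9, 15.4; 0.833: 7.6, 16.7; 1.25: 11.3, 16.6; 2.00: 19.0, 15.6; 4.00: 35.7, 13.0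
- Saturday's (time / d: over-reaction product / %, target / %): 0.625: 1.5, 16.2; 1.25: 4.4, 17.9; 2.00: 8.2, 18.5; 3.00: 12.7, 17.5; 4.00: 16.7, 16.8

(each reading ± 0.3 percentage points)

- which flask leads in amount of over-reaction product, in percent of the substrate charged ("all alike" within 1.5 percentage points) (elm / maple / birch / ash / all alike)
- how much over-reaction product is there at the end, in percent of the substrate charged: elm
- how much over-reaction product is there at the end, in percent of the substrate charged: maple
- how much over-reaction product is there at the end, in percent of the substrate charged: birch
- how much over-reaction product is there at the end, in percent of the substrate charged: ash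

- the analysis behind the earlier runs scatters by 0.3 percentage points, standard deviation
- steps under discussion: reagent -> decomposition product; intermediate A -> intermediate B; intermediate B <-> target; substrate + reagent -> intermediate A; substrate + reagent -> intermediate C; reagent + target -> over-reaction product; target <-> intermediate C

1. We call the pool the charged substrate not yet turned into over-reaction product. In Tuesday's run the pool falls from 77.5% at 2.00 d to 58.0% at 4.00 d. We take free reagent as charge minus substrate minus over-reaction product, about 0.134 M. The drain constant, the logarithmic fall of the pool per day and per molar of free reagent, is then 0.0451 M⁻¹ h⁻¹. Saturday's run, at a different reagent charge, reads 0.0462 M⁻¹ h⁻¹. The pool thus falls pseudo-first-order in the exposure E, the time integral of c(reagent), and the product share is 1 − exp(−D·E).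

2. Upper bound for maple: c(reagent) stays near zero until the feed matches the substrate, at 1.25 d, then ramps to 0.150 M at 5.0 d and holds. This gives E = 621 M·min and 37.3%.

3. Lower bound for maple: we charge the reagent loss at that upper share to every day after the lag, which gives 31.0%.

4. Going round again for maple: along the ramp the exposure grows with the square of time, so the mean share there is a third of its value at the feed's end, 26.2%. The reagent loss then comes to 46.5 M·min, and we commit to 35.1%.

5. Uncorrected exposure is larger in ash, 1300 M·min, than in elm, 1130 M·min, so we put ash ahead of elm and maple. Birch, whose pool is itself fed, gets no bracket from us.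

6. The forecast gives ash 55%, elm 51%, maple 33%, birch 38%, with ash leading. Its grounds include “held in a reservoir, so the pool drains”. Its maple value lies inside our bracket, below our own figure.

The flasks give elm 52.1%, maple 35.3%, birch 37.8%, ash 55.6%; ash leads.

    reagent → decomposition product (k = 3.70 × 10⁻⁵ h⁻¹)
    intermediate A → intermediate B (k = 0.0400 h⁻¹)
    intermediate B ⇌ target (K = 0.450, k = 0.110 h⁻¹)
    substrate + reagent → intermediate A (k = 0.200 M⁻¹ h⁻¹)
    substrate + reagent → intermediate C (k = 5.40 M⁻¹ h⁻¹)
    reagent + target → over-reaction product (k = 0.230 M⁻¹ h⁻¹)
    target ⇌ intermediate C (K = 1.60, k = 0.100 h⁻¹)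

In maple, the step from substrate and reagent to intermediate C has 70% of its turnover behind it at 1.20 d, whereas the over-reaction step reaches half of its turnover at 4.29 d. So in maple the over-reaction step runs later than the step into intermediate C, and at 5.00 d reagent stands at 68.6% of its charge. With substrate and the time held, reagent at 0.177 M or 0.225 M moves maple's answer by 5 points, so a run at such a charge is one place where the forecast's maple figure stops holding.

Maple read at 10 d: from 35.3% the drain constant gives 63.5%, and with that put back into the reagent, 62.4%. The computed flask gives 62.2%.

The numbers in the tables were computed for an exercise; noise was put on by code.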